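The runs were computed with constants of no real substance; the scatter is artificial.

1. The question is how this flask shares its product between side product and target at three times, so I turn it round: what would the numbers have to show for target to lead?

- east: substrate 0.38 M; reagent 0.25 M; free catalyst 0.25 mM; second catalyst 0.25 mM; run made earlier
- flask: substrate 0.25 M; reagent 0.250 M; free catalyst 0.25 mM; second catalyst 0.25 mM; time 10 min

- east (time / s: side product / %, target / %): 12.0: 21.4, 6.1; 25.0: 40.7, 10.7; 40.0: 58.1, 13.3; 50.0: 61.2, 14.3; 60.0: 68.5, 16.2

(scatter of a reading: 1 percentage point)

- the analysis behind the earlier runs scatters by 1 percentage point, standard deviation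

- share of side product in side product plus target at 4.0 s
- share of side product in side product plus target at 50 s
- share of side product in side product plus target at 10 min

2. At 60.0 s the east run gives 0.626 as the base-ten logarithm of side product over target, each a fraction of the substrate charged: the odds exponent, the logarithm of a selectivity factor.

3. Target leads below zero, so the east ratio has to fall by a factor of 4.23.

4. At 12.0 s the east reading gives 0.545, with a scatter of 1 percentage point on a small target reading. That drift of 0.0810 is smaller than the 0.626 still to go to zero.

5. I expect this flask to climb from about 0.545 to about 0.626, a final share near 80.9%, though one run cannot show how the exponent moves with the substrate charge.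

6. The forecast gives 77.5% (73% to 81%), 79% (75.5% to 82%) and 79.8% (76% to 84%), holding that “side product probably does not consume reagent”. Its final exponent of 0.597 is lower than mine.

7. The flask gives 71.8% at 4.0 s, 78.3% at 50 s and 81.0% at 10 min.

    substrate + free catalyst ⇌ free catalyst + open intermediate (K = 1.40, k = 900 M⁻¹ s⁻¹)
    second catalyst + open intermediate ⇌ catalyst intermediate (K = 12.0 M⁻¹, k = 460 M⁻¹ s⁻¹)
    reagent + catalyst intermediate → second catalyst + target (k = 60.0 M⁻¹ s⁻¹)
    second catalyst → spent catalyst (k = 0.0290 s⁻¹)
    open intermediate → side product (k = 0.0470 s⁻¹)

8. At 5.00 min the flask holds second catalyst at 0.0355% and spent catalyst at >99.9% of the second catalyst charged, with reagent at 81.0% of its own charge. The flask's exponent goes from 0.406 at 4.0 s to 0.630 at 10 min, against the reading of 0.626 from the east run at 60.0 s. The neighbour flask charged with 0.10 M of substrate ends with target at 22.2% and side product at 77.8%, an exponent of 0.545, which is 0.0833 below this flask's exponent at 10 min.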